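## Retrosynthetic overview
1. (+)-Neoolivil comes from the all-trans 2,5-diaryl-THF-3,4-diester by one global hydride reduction (esters to CH2OH, phenol pivalates removed).
2. Both C2–Ar and C5–Ar bonds come from a twofold Ni/photoredox decarboxylative arylation of a THF-2,5-dicarboxylic acid. The C3/C4 esters direct each aryl group trans.
3. The only ring (THF) is closed before the aryl groups arrive, by 5-exo-tet C–O displacement of an α-triflate within a C2-symmetric 1,4-diol.
4. The C3–C4 (lignan 8–8′) bond comes from anodic oxidative homocoupling of the dilithio dianion of dimethyl L-malate. The malate carbinol sets both new stereocentres.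
5. Two L-malates supply all six aliphatic carbons, the ring oxygen and all chirality. 4-Bromoguaiacol supplies both arenes.

Assumption: the SMILES decodes to the C2-symmetric, all-trans (2R,3S,4S,5R) isomer, and dimethyl L-malate and 4-bromo-2-methoxyphenol are taken as commercial.

## Route

**Step 1**
Reactants: **1**, dimethyl (S)-malate (2 equiv)
Product: **2**, tetramethyl (1S,2R,3R,4S)-1,4-dihydroxybutane-1,2,3,4-tetracarboxylate. This is the C2-symmetric C3–C3′ malate dimer, with each OH anti to the new C–C bond.
Conditions: LiHMDS (2.1 equiv), THF, −78 → −20 °C. Then divided cell, RVC anode / Pt cathode (catholyte LiTFSI/THF + HFIP), Cp2Fe (10 mol %), LiTFSI (0.3 M)/THF, −70 °C, constant current, 1.05 F per mol of **1**. AcOH quench at −70 °C.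
Reagents that add atoms: none
Why: Proposed new method: anodically regenerated ferrocenium removes one electron from the Li-chelated alkoxide–enolate dianion, the resulting α-ester radical adds to a neighbouring enolate within the lithium aggregate (or pairs with a second radical), a second oxidation completes the C3–C3′ bond, and each carbon reacts on the face anti to the C2–CO2Me of its six-membered Li chelate so that two (S)-units give the (2R,3R) anti,anti dimer; the alkoxide (not an ether) at the β-position blocks E1cB loss; the closest known reaction types are anodic or ferrocenium oxidative homocoupling of lithium ester enolates to succinates and Fráter–Seebach anti-alkylation of malate dianions.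

**Step 2**
Reactants: **2**
Product: **3**, tetramethyl (2R,3R,4R,5S)-oxolane-2,3,4,5-tetracarboxylate. It is 3,4-trans and 2,5-cis; the C2 ester (inverted centre) is trans to the C3 ester, and the C5 ester (retained centre) is cis to the C4 ester.
Conditions: Tf2O (1.05 equiv), pyridine (3 equiv), CH2Cl2, −78 → 0 °C
Reagents that add atoms: none
Why: Mono-triflation of either homotopic OH gives an α-triflyloxy ester that the remaining OH displaces by intramolecular SN2 (5-exo-tet, inversion), the same closure that converts 2-O-triflyl aldonates into 2,5-anhydroaldonates, and C3/C4 are untouched.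

**Step 3**
Reactants: **3**
Product: **4**, (2R,3R,4R,5S)-3,4-bis(methoxycarbonyl)oxolane-2,5-dicarboxylic acid
Conditions: Me3SnOH (4.5 equiv), 1,2-DCE, 60 °C; 5 % KHSO4 wash
Reagents that add atoms: trimethyltin hydroxide, C[Sn](C)(C)O (supplies the two carboxyl OH oxygens)
Why: Chemoselective non-basic ester hydrolysis, in which the C2/C5 esters are activated by the α-oxygen and have only one neighbour, the C3/C4 esters are doubly flanked, and the neutral tin reagent avoids C3/C4 epimerisation and retro-oxa-Michael opening.

**Step 4** (side branch)
Reactants: **5**, 4-bromo-2-methoxyphenol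
Product: **6**, 4-bromo-2-methoxyphenyl pivalate
Conditions: PivCl (1.1 equiv), Et3N, DMAP (cat.), CH2Cl2, 0 °C → rt
Reagents that add atoms: pivaloyl chloride, CC(C)(C)C(=O)Cl
Why: Standard phenol acylation, where the pivalate masks the oxidisable phenol, makes the C–Br bond less electron-rich for oxidative addition, and is removed for free in the last step.

**Step 5**
Reactants: **4** and **6** (3 equiv)
Product: **7**, dimethyl (2R,3R,4R,5R)-2,5-bis[3-methoxy-4-(pivaloyloxy)phenyl]oxolane-3,4-dicarboxylate (all-trans, C2-symmetric)
Conditions: Ir[dF(CF3)ppy]2(dtbbpy)PF6 (2 mol %), NiCl2·glyme (20 mol %), dtbbpy (20 mol %), Cs2CO3 (2.2 equiv), DMF, 450 nm LEDs, 25 °C, 48 h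
Reagents that add atoms: none (aryl groups come from **6**; 2 CO2 are lost)
Why: Metallaphotoredox decarboxylative arylation of α-oxy acids, in which each caesium carboxylate is oxidised by excited Ir and loses CO2 to give a planar 2-oxolanyl radical that ArNi captures anti to the adjacent C3/C4 ester, so the irregular C2/C5 configuration of **4** converges to 2,3-trans/4,5-trans.

**Step 6**
Reactants: **7**
Product: **8**, (+)-neoolivil, 4,4′-[(2R,3S,4S,5R)-3,4-bis(hydroxymethyl)oxolane-2,5-diyl]bis(2-methoxyphenol)
Conditions: LiAlH4 (8 equiv), THF, 0 °C → rt; Rochelle salt / pH 7 buffer work-up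
Reagents that add atoms: none
Why: LiAlH4 ester reduction converts both methyl esters to CH2OH and cleaves both aryl pivalates in one operation without touching a stereocentre (the C3/C4 descriptors change R→S only through CIP priority), and the neutral work-up avoids benzylic ionisation.

## Compound list
1 | dimethyl (S)-malate | COC(=O)C[C@H](O)C(=O)OC | starting material
2 | tetramethyl (1S,2R,3R,4S)-1,4-dihydroxybutane-1,2,3,4-tetracarboxylate | COC(=O)[C@@H](O)[C@H](C(=O)OC)[C@@H](C(=O)OC)[C@H](O)C(=O)OC | intermediate
3 | tetramethyl (2R,3R,4R,5S)-oxolane-2,3,4,5-tetracarboxylate | COC(=O)[C@H]1O[C@@H](C(=O)OC)[C@H](C(=O)OC)[C@H]1C(=O)OC | intermediate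
4 | (2R,3R,4R,5S)-3,4-bis(methoxycarbonyl)oxolane-2,5-dicarboxylic acid | OC(=O)[C@H]1O[C@@H](C(=O)O)[C@H](C(=O)OC)[C@H]1C(=O)OC | intermediate
5 | 4-bromo-2-methoxyphenol | COc1cc(Br)ccc1O | starting material
6 | 4-bromo-2-methoxyphenyl pivalate | COc1cc(Br)ccc1OC(=O)C(C)(C)C | intermediate
7 | dimethyl (2R,3R,4R,5R)-2,5-bis[3-methoxy-4-(pivaloyloxy)phenyl]oxolane-3,4-dicarboxylate | COc1cc([C@@H]2O[C@@H](c3ccc(OC(=O)C(C)(C)C)c(OC)c3)[C@H](C(=O)OC)[C@H]2C(=O)OC)ccc1OC(=O)C(C)(C)C | intermediate
8 | (+)-neoolivil | COc1cc([C@@H]2O[C@@H](c3ccc(O)c(OC)c3)[C@H](CO)[C@H]2CO)ccc1O | target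

## Summary
Total steps: 6. Longest linear sequence: 5 (Steps 1, 2, 3, 5, 6).

Three steps most likely to fail:
1. **Step 1 (proposed new step).**
   - Risks: the C3 radical may abstract the hydridic alkoxide C2–H, giving net oxidation to oxaloacetate. Facial selectivity may be only moderate, giving anti,syn dimer. The dimer may lactonise on warming.
   - Fallback (known chemistry): abandon the dianion and the cell. Protect **1** as its TBS ether and form the ketene silyl acetal (LDA/TMSCl, internal quench). Then use the established TiCl4-mediated oxidative dimerisation of ketene silyl acetals to succinates, relying on open-chain 1,2-induction, and desilylate to **2** (+3 steps).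
2. **Step 5.**
   - Risks: protodecarboxylation, stalling at mono-arylation, or eroded trans selectivity on a crowded diacid.
   - Fallback: generate the radicals reductively instead of oxidatively. Convert **4** to its bis(N-hydroxyphthalimide) ester. Then run the Ni-electrocatalytic decarboxylative cross-electrophile arylation with the aryl iodide analogue of **6**, one carboxyl at a time if needed.
3. **Step 2.**
   - Risks: β-elimination of the α-triflate (the C3–H is acidic) to an alkylidene succinate, or competing γ-lactonisation.
   - Fallback: reverse the order of ring formation (+3 steps).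
     - Let **2** bis-lactonise (cat. TsOH) to the cis-fused 3,7-dioxabicyclo[3.3.0]octane-2,6-dione-4,8-diester.
     - Free the two methyl esters and run the same double arylation on the convex face.
     - Reduce with LiAlH4 to the 1,4-diaryl tetraol and silylate the phenols and primary OH groups (TBSCl).
     - Close the THF last by benzylic cyclodehydration of the 1,4-diol (MsCl/Et3N), then remove silyl groups with TBAF.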